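## Structural features

The target is a C15 dibromo ether in which a 7-oxabicyclo[2.2.1]heptane (C1 methyl, C2 bromo, C3, C4, C5, C6, O7) is joined through its bridgehead C4 by a single C–C bond to C1′ of a 4-bromo-3,3-dimethylcyclohexane. It has five stereocentres, C1, C2 and C4 in the bicycle and C1′ and C4′ on the cyclohexane; C4 and C1′ are neighbours across the inter-ring bond and C4′ stands next to the quaternary C3′. The three bicycle centres are coupled: the O7 bridge ties C1 to C4 and the endo bromine at C2 lies anti to the C1–O7 bond, so all three follow once it is settled which of the two carbon arms leaving C4 carries the bromine. On the cyclohexane the bromine and the bicycle are trans and both equatorial. The fragile groups are the neopentylic secondary C4′–Br bond (ionisation with methyl shift, elimination, single-electron reduction), the β-bromo ether at C2 (reductive ring opening) and the strained, acid-labile ether bridge. The real difficulty is the relative configuration between the two ring systems, since only the C4–C1′ bond links them and the cyclohexane centres can exert little control over C4. The key step exploits the latent symmetry of the carbocycle C4–C3–C2–C1–C6–C5: with an exocyclic methylene on C1 and no bromine on C2 the arms C3–C2 and C5–C6 are identical, C4 is not stereogenic, and the whole ring can be assembled on the carbonyl carbon of a cyclohexanecarboxylate that already holds C1′ and C4′.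

## Logic of the disconnections

18 ⇒ 17. The O7–C1 and C2–Br bonds are cut together, because both arise in one anti addition across a C1=C2 alkene with the C4 hydroxyl as internal nucleophile. This removes the bicycle, one bromine and two stereocentres, and leaves a cyclohexenol whose only stereocentre in that ring is the carbinol carbon. The forward step must be regioselective for oxygen at the methyl-bearing carbon and stereospecific, and the carbinol configuration of 17 must be correct because it decides all three bicycle centres.

17 ⇒ 16. No skeletal bond is cut; the ring alkene is moved back to the exocyclic position. This erases the last stereocentre of the oxygenated ring and makes that ring symmetric. The forward step must choose between two ring methylenes that differ only through the remote chirality of the cyclohexyl group, so it needs catalyst control; it is the most demanding operation of the route.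

16 ⇒ 11 + 14. The bonds C4–C3 and C4–C5 are cut. Both arms are identical and meet at one carbon at the ester oxidation level, so a five-carbon 1,5-dimetal reagent and an ester are the natural partners. The cut is convergent, separates an achiral C6 piece from the chiral ring, and creates no stereocentre. The forward step must close the ring rather than oligomerise, and must leave the secondary bromide and the α-stereocentre of 11 untouched.

14 ⇒ 13 ⇒ 12. Two C–Mg bonds are traced back to two C–Br bonds and then to two C–O bonds. These are functional-group changes on a symmetric chain. The demands are neutral bromination (no alkene migration, no HBr addition) and suppression of Wurtz coupling during magnesium insertion.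

11 ⇒ 10 ⇒ 9. The ester O–CH3 bond is cut and the carboxyl group is taken back to the aldehyde, which is the direct product of a one-carbon homologation. C1′ is epimerisable only at the aldehyde stage, so its configuration is set there under equilibrium and the epimers are separated at 11. The forward steps must not epimerise C1′ further or disturb C4′–Br.

9 ⇒ 5 + 6. The exocyclic C1′–C bond is cut (formed as the C=C bond of 8), which reduces the problem to a ketone with a single stereocentre. The basic ylide 7 must add to the carbonyl faster than it enolises a γ-bromo ketone.

5 ⇒ 4. No bond is cut; the enantiomers are separated. No catalyst-controlled bromocyclisation can be relied on for this substrate class, so the ring is made as a racemate and resolved at the earliest, cheapest point.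

4 ⇒ 3 ⇒ 1. The bonds C2′–C3′ and C4′–Br are cut, since a bromine next to a gem-dimethyl carbon is the signature of a bromonium-initiated cyclisation of a prenyl group. Then the enol O–acyl bond is cut, which leads back to a commercial acyclic ketone. The forward step needs Br+ to go to the prenyl alkene and not to the enol terminus, which is why an enol ester and not a silyl enol ether is used, and it needs the kinetic (terminal) enolate.

## Other disconnections considered

Alternative 1: The cut is C4–C5 and C1–C6, so the unsubstituted two-carbon bridge becomes a dienophile. In the forward direction the furan 3-bromo-5-[(1S,4S)-4-bromo-3,3-dimethylcyclohexyl]-2-methylfuran A1 and the dienophile 2,2,2-trifluoroethyl prop-2-enoate A2 would combine in a Lewis-acid-catalysed [4+2] cycloaddition. The product would be the bicyclic ester 2,2,2-trifluoroethyl (1R,2S,4R)-6-bromo-4-[(1S,4S)-4-bromo-3,3-dimethylcyclohexyl]-1-methyl-7-oxabicyclo[2.2.1]hept-5-ene-2-carboxylate A3, drawn as the endo ester; its regio- and exo isomers would converge once the ester is removed. In A3 the ring bromine takes the locant 6, because it sits on the alkene carbon next to the methyl-bearing bridgehead (the carbon that becomes C2 of the target); a 5-bromo locant would describe the regioisomer with bromine next to C4.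

In its favour, one step would create the complete oxabicycle with the O7 bridge, the C4–C1′ bond would come in with A1, and the position of the ring bromine is fixed by the furan substitution. A point on which this plan is the equal or the better of the chosen one: enantioselective furan–acrylate cycloadditions under chiral cationic Lewis acids are an established class for simple furans, and the fluorinated ester of A2 is the dienophile type used there. The step that relates C1 and C4 to the cyclohexane would thus rest on precedent at least as good as that of the cobalt isomerisation chosen here.

Against it, a 2,3,5-trisubstituted furan such as A1, with an electron-withdrawing bromine and a bulky secondary alkyl group, is a poor diene, and furan adducts revert easily. After the key step the ester of A3 would have to be removed (saponification, radical decarboxylation in the presence of three C–Br bonds) and the bromoalkene hydrogenated from the exo face without hydrogenolysis of one vinylic and two alkyl C–Br bonds. In comparison, both plans fix C1 and C4 together and need an external chiral influence to relate them to C1′. Mechanistically a reversible, electronically mismatched cycloaddition stands against a polar double addition that needs only chemoselectivity. In step economy the chosen plan is shorter by about two steps after ring formation, and A1 would itself need several steps from the acid 10.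

Alternative 2: The cut is C4–C5 and C3–C2, with no ring closure. The ate complex from the alkenyl boronate 2-{1-[(1S,4S)-4-bromo-3,3-dimethylcyclohexyl]ethenyl}-4,4,5,5-tetramethyl-1,3,2-dioxaborolane A4 and the organolithium (3-methylbut-3-en-1-yl)lithium A5 would react with the electrophile bromoethene A6 under enantioselective palladium catalysis. The homoallyl group would migrate from boron to C4 while the vinyl group bonds to C3. The product would be the tertiary boronate 2-{(4R)-4-[(1S,4S)-4-bromo-3,3-dimethylcyclohexyl]-7-methylocta-1,7-dien-4-yl}-4,4,5,5-tetramethyl-1,3,2-dioxaborolane A7. Oxidation of the C–B bond of A7 with retention, followed by ring-closing metathesis, would then lead to 17.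

In its favour, and better than the chosen plan on this point, C4 would be created directly as a stereocentre with two different arms, by a metallate shift whose enantiocontrol is documented for α-substituted alkenyl boronates. No desymmetrisation would be needed.

Against it, A4 would need about three extra steps from the acid series, and its α-substituent is a bulky secondary alkyl group, a demanding case for the shift. The primary alkyllithium A5 would have to be generated and used next to the secondary bromide of A4, and A6 is a gas that must be dosed. Three steps would then follow the key step instead of two. In comparison, both plans attach two carbon groups to the same carbon, the chosen one to an electrophilic ester carbon in a single flask, this one to a boron-bound alkene carbon in a three-component coupling. In stereochemical security A7 is the stronger intermediate. In step economy the chosen plan is shorter by roughly three steps. The fallback to the key step borrows the metathesis endgame of this alternative.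

Alternative 3: The cut is C2′–C3′ and C4′–Br. A bromonium donor would attack the prenyl alkene of the bridgehead diene (1R,2R,4S)-2-bromo-1-methyl-4-(6-methylhepta-1,5-dien-2-yl)-7-oxabicyclo[2.2.1]heptane A8. The 1,1-disubstituted alkene would close the ring through a chair and the C1′ cation would lose a ring proton, giving the cyclohexene (1R,2R,4S)-2-bromo-4-[(4S)-4-bromo-5,5-dimethylcyclohex-1-en-1-yl]-1-methyl-7-oxabicyclo[2.2.1]heptane A9.

In its favour, and better than the chosen plan on this point, the sensitive neopentylic bromide would be made last and meet only one further step. In the chosen route it is carried through nine steps, including a Grignard reaction and a cobalt hydride. The ring-forming event is of the same bromonium cyclisation type as step 2 of the chosen route, so on that point the two plans are equal.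

Against it, the bromonium ion would form far from the bicycle of A8, so C4′ would be expected as a mixture of both configurations unless an enantioselective bromonium transfer were available. The terminating cation at C1′ lies next to the oxygen-bearing bridgehead and could escape by a 1,2-shift that opens the strained ether. The alkene of A9 would then have to be hydrogenated to set C1′ trans to bromine with no directing group and two alkyl C–Br bonds at risk. In comparison, the step count could be equal to or lower than that of the chosen plan, but two stereocentres (C4′, C1′) would be left to late, weakly controlled steps, and A8 would still need an enantioselective entry to the oxabicycle. The chosen plan brings C1′ and C4′ in with a resolved, purified precursor.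

Key step: step 9

Remark: 12 and the bromonium salt of step 2 are taken as catalogue compounds. The sense of induction of the cobalt ligand on this carbinol cannot be assigned in advance, so the ligand antipode that leads to 17 is to be chosen in a small trial.

## Route

Step 1
Reactants: 1 6-methylhept-5-en-2-one (sulcatone)
Product: 3 6-methylhepta-1,5-dien-2-yl acetate, via lithium 6-methylhepta-1,5-dien-2-olate 2 (not isolated)
Conditions: LiN(iPr)2, THF, −78 °C; cannulated into Ac2O (3 equiv), THF, −78 → 0 °C
Reagents that add atoms: acetic anhydride, CC(=O)OC(C)=O
Why: Kinetic deprotonation of the methyl ketone gives the less substituted enolate 2, and inverse addition to excess anhydride acylates it on oxygen (enolate trapping as an enol ester). An enol ester is far less nucleophilic towards Br+ than the trisubstituted alkene, which step 2 requires; the small share of internal enol acetate cannot close a six-membered ring and is removed after step 2.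

Step 2
Reactants: 3 6-methylhepta-1,5-dien-2-yl acetate
Product: 4 rac-4-bromo-3,3-dimethylcyclohexan-1-one
Conditions: [Et2SBr][SbBrCl5] (1.1 equiv), MeNO2, −25 °C, 10 min; H2O quench
Reagents that add atoms: bromodiethylsulfonium bromopentachloroantimonate, CC[S+](Br)CC.Br[Sb-](Cl)(Cl)(Cl)(Cl)Cl
Why: Bromonium-initiated cation–olefin cyclisation: Br+ goes to the electron-rich trisubstituted alkene, the enol acetate terminus attacks the tertiary carbon of the bromonium ion through a chair (6-endo closure, C2′–C3′ formed anti to the new C4′–Br bond), and the acetoxy-stabilised cation loses its acetyl group to leave the ketone. C4′ is formed without control, hence the racemate; the non-nucleophilic counter-ion and polar solvent disfavour dibromide formation.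

Step 3
Reactants: 4 rac-4-bromo-3,3-dimethylcyclohexan-1-one
Product: 5 (4S)-4-bromo-3,3-dimethylcyclohexan-1-one
Conditions: preparative SFC, amylose tris(3,5-dimethylphenylcarbamate) stationary phase, CO2/MeOH, 35 °C
Reagents that add atoms: none
Why: Physical separation of the enantiomers of a small rigid ketone at the cheapest point of the sequence; no stereocentre is formed. The (S) antipode is to be identified by anomalous-dispersion X-ray analysis of a crystalline hydrazone derivative, bromine serving as the heavy atom.

Step 4
Reactants: 5 (4S)-4-bromo-3,3-dimethylcyclohexan-1-one; 6 (methoxymethyl)triphenylphosphonium chloride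
Product: 9 (4S)-4-bromo-3,3-dimethylcyclohexane-1-carbaldehyde (C1 epimers), via (methoxymethylidene)triphenylphosphorane 7 (not isolated), via (1S)-1-bromo-4-(methoxymethylidene)-2,2-dimethylcyclohexane 8 (not isolated)
Conditions: 6 (1.5 equiv), KN(SiMe3)2 (1.4 equiv), THF, 0 °C; 5, −78 → 0 °C; then 2 M aq. HCl, THF, rt, until the epimer ratio is constant
Reagents that add atoms: water, O
Why: Wittig reaction of ylide 7 with the unhindered ketone gives enol ether 8 (E/Z irrelevant), and acid hydrolysis unmasks the homologous aldehyde without touching C4′. The new C1′ centre equilibrates through the enol; the diequatorial trans (1S,4S) epimer should predominate, though not exclusively, because the cis epimer can place bromine axial at little cost.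

Step 5
Reactants: 9 (4S)-4-bromo-3,3-dimethylcyclohexane-1-carbaldehyde (C1 epimers)
Product: 10 (4S)-4-bromo-3,3-dimethylcyclohexane-1-carboxylic acid (C1 epimers)
Conditions: NaClO2, NaH2PO4, 2-methylbut-2-ene, t-BuOH/H2O, 0 °C → rt
Reagents that add atoms: sodium chlorite, [Na+].[O-]Cl=O
Why: Pinnick oxidation at pH 3–4 converts the aldehyde to the acid without enolisation, so the epimer ratio of 9 is carried over and the bromide is untouched; 2-methylbut-2-ene scavenges hypochlorous acid.

Step 6
Reactants: 10 (4S)-4-bromo-3,3-dimethylcyclohexane-1-carboxylic acid (C1 epimers)
Product: 11 methyl (1S,4S)-4-bromo-3,3-dimethylcyclohexane-1-carboxylate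
Conditions: HCl (1.25 M in MeOH), MeOH, 40 °C; silica gel chromatography (cis epimer removed)
Reagents that add atoms: methanol, CO
Why: Fischer esterification under anhydrous acid neither epimerises C1′ nor disturbs the secondary bromide. The diequatorial trans ester and its cis epimer (axial bromine) differ in shape and polarity and should separate on silica, giving the key-step precursor as one stereoisomer.

Step 7
Reactants: 12 3-methylidenepentane-1,5-diol
Product: 13 1,5-dibromo-3-methylidenepentane
Conditions: CBr4 (2.4 equiv), PPh3 (2.5 equiv), CH2Cl2, 0 °C → rt
Reagents that add atoms: tetrabromomethane, BrC(Br)(Br)Br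
Why: Appel bromination replaces both primary hydroxyls by SN2 displacement of alkoxyphosphonium ions under neutral conditions, so the 1,1-disubstituted alkene neither migrates nor adds HBr.

Step 8
Reactants: 13 1,5-dibromo-3-methylidenepentane
Product: 14 (3-methylidenepentane-1,5-diyl)bis(magnesium bromide)
Conditions: Mg turnings (4 equiv, I2 crystal), THF, 35–40 °C, slow addition of 13 (final ca. 0.3 M); titrated, used at once
Reagents that add atoms: magnesium, [Mg]
Why: Magnesium inserts into both primary C–Br bonds as in the preparation of pentane-1,5-diylbis(magnesium bromide); slow addition at moderate dilution limits Wurtz coupling. The homoallylic C–Mg termini can only undergo a degenerate cyclopropylcarbinyl interconversion.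

Step 9
Reactants: 11 methyl (1S,4S)-4-bromo-3,3-dimethylcyclohexane-1-carboxylate; 14 (3-methylidenepentane-1,5-diyl)bis(magnesium bromide)
Product: 16 1-[(1S,4S)-4-bromo-3,3-dimethylcyclohexyl]-4-methylidenecyclohexan-1-ol, via bromo{6-[(1S,4S)-4-bromo-3,3-dimethylcyclohexyl]-3-methylidene-6-oxohexyl}magnesium 15 (not isolated)
Conditions: 14 (1.3 equiv, 0.3 M in THF), 11 added in THF over 1 h at 0 °C, then rt, 2 h; sat. aq. NH4Cl
Reagents that add atoms: none
Why: One C–Mg bond of 14 adds to the ester carbonyl and the tetrahedral adduct loses methoxide to give keto-Grignard 15, whose remaining C–Mg bond then adds to the new ketone, so that C4–C3 and C4–C5 are both made on the former ester carbon. The closest known reaction type is the annulation of carboxylic esters with pentane-1,5-diylbis(magnesium bromide) to 1-substituted cyclohexanols. The single ring closes by 6-exo-trig addition of the tethered carbanion to the C=O group, which should outrun a second intermolecular addition because the chain end is held five atoms from the carbonyl. No stereocentre is created: the two arms are identical and a mirror plane passes through the carbinol carbon and the methylidene carbon, so 16 carries only the stereocentres brought in with 11. The step needs chemoselectivity for the ester and the transient ketone over the C4′–Br bond, which the inertness of a hindered neopentylic secondary bromide towards uncatalysed Grignard reagents at 0 °C should secure (magnesium free of transition metals avoids Kumada-type coupling). Addition must also beat α-deprotonation at C1′; an unhindered primary alkylmagnesium and a cyclohexanecarboxylate at low temperature favour addition, so C1′ is expected to be carried through unchanged. The exocyclic methylene is inert here and serves later as both the C1 methyl and the C1=C2 alkene.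

Step 10
Reactants: 16 1-[(1S,4S)-4-bromo-3,3-dimethylcyclohexyl]-4-methylidenecyclohexan-1-ol
Product: 17 (1S)-1-[(1S,4S)-4-bromo-3,3-dimethylcyclohexyl]-4-methylcyclohex-3-en-1-ol
Conditions: CoBr2 (5 mol%), ligand L (6 mol%), NaBHEt3 (12 mol%), toluene, rt, 15 min; then 16, 0 °C → rt; L = the 4-tert-butyl-2-{6-[1-(2,6-diisopropylphenylimino)ethyl]pyridin-2-yl}-4,5-dihydrooxazole enantiomer that leads to 17
Reagents that add atoms: none
Why: Proposed new method: the cobalt hydride formed from CoBr2, the chiral tridentate ligand and NaBHEt3 should add to the exocyclic alkene in the Markovnikov sense to give a tertiary alkylcobalt at C1, and β-hydride elimination towards one of the two diastereotopic ring methylenes (C2 rather than C6), selected in the chiral pocket, releases the trisubstituted ring alkene, the thermodynamic sink. That choice of arm is what makes the carbinol carbon C4 stereogenic and (S); the closest known reaction type is the cobalt-hydride-catalysed desymmetrising isomerisation of 4-substituted methylidenecyclohexanes to 4-substituted 1-methylcyclohexenes, here extended to a 4,4-disubstituted ring with a free tertiary hydroxyl and a remote secondary bromide. The hydride is generated before the substrate is added so that NaBHEt3 does not meet the C–Br bond.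

Step 11
Reactants: 17 (1S)-1-[(1S,4S)-4-bromo-3,3-dimethylcyclohexyl]-4-methylcyclohex-3-en-1-ol
Product: 18 (1R,2R,4S)-2-bromo-4-[(1S,4S)-4-bromo-3,3-dimethylcyclohexyl]-1-methyl-7-oxabicyclo[2.2.1]heptane
Conditions: NBS (1.1 equiv), CH2Cl2, 0 °C, dark
Reagents that add atoms: N-bromosuccinimide, O=C1CCC(=O)N1Br
Why: Bromoetherification: the bromonium ion forms reversibly on either face of the C1=C2 alkene, but only the one anti to the hydroxyl can be opened, by transannular attack of the C4 oxygen at the more substituted carbon C1 through a boat conformer (attack at C2 would give an oxetane). Anti addition places bromine endo at C2, so C1 (R) and C2 (R) follow from the (S) carbinol of 17; the closest precedent is the halocyclisation of 1-substituted 4-methylcyclohex-3-en-1-ols of the terpinen-4-ol type to 2-halo-1,4-cineoles.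

## Compound list

1 | 6-methylhept-5-en-2-one (sulcatone) | CC(=O)CCC=C(C)C | starting material
2 | lithium 6-methylhepta-1,5-dien-2-olate | [Li+].[O-]C(=C)CCC=C(C)C | intermediate
3 | 6-methylhepta-1,5-dien-2-yl acetate | CC(=O)OC(=C)CCC=C(C)C | intermediate
4 | rac-4-bromo-3,3-dimethylcyclohexan-1-one (racemate) | CC1(C)CC(=O)CCC1Br | intermediate
5 | (4S)-4-bromo-3,3-dimethylcyclohexan-1-one | CC1(C)CC(=O)CC[C@@H]1Br | intermediate
6 | (methoxymethyl)triphenylphosphonium chloride | COC[P+](c1ccccc1)(c1ccccc1)c1ccccc1.[Cl-] | starting material
7 | (methoxymethylidene)triphenylphosphorane | COC=P(c1ccccc1)(c1ccccc1)c1ccccc1 | intermediate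
8 | (1S)-1-bromo-4-(methoxymethylidene)-2,2-dimethylcyclohexane (E/Z mixture) | CC1(C)CC(=COC)CC[C@@H]1Br | intermediate
9 | (4S)-4-bromo-3,3-dimethylcyclohexane-1-carbaldehyde (C1 epimers, trans expected as major) | CC1(C)CC(C=O)CC[C@@H]1Br | intermediate
10 | (4S)-4-bromo-3,3-dimethylcyclohexane-1-carboxylic acid (C1 epimers) | CC1(C)CC(C(=O)O)CC[C@@H]1Br | intermediate
11 | methyl (1S,4S)-4-bromo-3,3-dimethylcyclohexane-1-carboxylate | CC1(C)C[C@@H](C(=O)OC)CC[C@@H]1Br | intermediate
12 | 3-methylidenepentane-1,5-diol | C=C(CCO)CCO | starting material
13 | 1,5-dibromo-3-methylidenepentane | C=C(CCBr)CCBr | intermediate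
14 | (3-methylidenepentane-1,5-diyl)bis(magnesium bromide) | C=C(CC[Mg]Br)CC[Mg]Br | intermediate
15 | bromo{6-[(1S,4S)-4-bromo-3,3-dimethylcyclohexyl]-3-methylidene-6-oxohexyl}magnesium | CC1(C)C[C@@H](C(=O)CCC(=C)CC[Mg]Br)CC[C@@H]1Br | intermediate
16 | 1-[(1S,4S)-4-bromo-3,3-dimethylcyclohexyl]-4-methylidenecyclohexan-1-ol | CC1(C)C[C@@H](C2(O)CCC(=C)CC2)CC[C@@H]1Br | intermediate
17 | (1S)-1-[(1S,4S)-4-bromo-3,3-dimethylcyclohexyl]-4-methylcyclohex-3-en-1-ol | CC1(C)C[C@@H]([C@]2(O)CCC(C)=CC2)CC[C@@H]1Br | intermediate
18 | (1R,2R,4S)-2-bromo-4-[(1S,4S)-4-bromo-3,3-dimethylcyclohexyl]-1-methyl-7-oxabicyclo[2.2.1]heptane | CC1(C)C[C@@H]([C@@]23CC[C@@](C)(O2)[C@H](Br)C3)CC[C@@H]1Br | target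

## Step count and least certain steps

Total: 11 steps. Longest linear sequence: 9 steps from 1 (steps 1–6, then 9–11); the side branch from 12 to 14 has 2 steps.

**Step 10 (isomerisation).** This is the least certain operation. The most likely failures are deactivation or diversion of the low-valent cobalt hydride by the free tertiary hydroxyl, halogen abstraction from the secondary C–Br bond (reductive debromination), and weak discrimination between the two ring arms, because the element nearest the reacting alkene is a fully substituted carbinol and not the C–H stereocentre of the precedents. The fallback sets out from 16 and returns at 18, using known chemistry without catalyst control. 16 is isomerised by hydrogen-atom-transfer catalysis ([Co(C36H52N2O2)Cl], the chlorocobalt complex of N,N′-bis(3,5-di-tert-butylsalicylidene)cyclohexane-1,2-diamine, with PhSiH3, benzene, rt). This should give a near-statistical mixture of 17 and its carbinol epimer (1R)-1-[(1S,4S)-4-bromo-3,3-dimethylcyclohexyl]-4-methylcyclohex-3-en-1-ol F1. The mixture is carried through the conditions of step 11, which should give 18 beside (1S,2S,4R)-2-bromo-4-[(1S,4S)-4-bromo-3,3-dimethylcyclohexyl]-1-methyl-7-oxabicyclo[2.2.1]heptane F2. The two rigid diastereomers are then separated by chromatography, at the price of half the material.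

**Step 9 (key step).** The most likely failure is incomplete annulation. After the first addition the second C–Mg bond may be lost to proton transfer (enolisation of the intermediate ketone, which would also erode C1′) or to intermolecular addition, giving open-chain and oligomeric alcohols. A bis-Grignard solution contaminated by Wurtz products or half-formed reagent would make this worse. The fallback sets out from 11 and returns at 17, so that it also bypasses step 10; it forms the same two bonds at the former ester carbon one after the other. 11 is converted with MeNHOMe·HCl and iPrMgCl (THF, −20 °C) into (1S,4S)-4-bromo-N-methoxy-N,3,3-trimethylcyclohexane-1-carboxamide F3. Addition of (3-methylbut-3-en-1-yl)magnesium bromide F4, made from commercial 4-bromo-2-methylbut-1-ene and magnesium, should give 1-[(1S,4S)-4-bromo-3,3-dimethylcyclohexyl]-4-methylpent-4-en-1-one F5. Catalytic asymmetric allylboration of this ketone (allylboronic acid diisopropyl ester, 3,3′-dibromo-1,1′-bi-2-naphthol of the appropriate handedness, t-BuOH, toluene) should give (4S)-4-[(1S,4S)-4-bromo-3,3-dimethylcyclohexyl]-7-methylocta-1,7-dien-4-ol F6. Ring-closing metathesis with the second-generation Grubbs catalyst RuCl2(=CHPh)(PCy3)(H2IMes) in CH2Cl2 then closes the trisubstituted ring alkene of 17.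

**Step 2 (bromocyclisation).** The most likely failure is misdirected bromination: attack at the enol acetate terminus, or capture of the bromonium ion by halide before the weakly nucleophilic terminus can close the ring. The fallback sets out from 3 and returns at 4. Hg(OCOCF3)2 in MeNO2 at −20 °C (divalent mercury is a softer electrophile that is not captured by its counter-ion) should effect the same cyclisation. After a NaCl wash this gives racemic 4-(chloromercurio)-3,3-dimethylcyclohexan-1-one F7, which is converted into 4 by brominative demercuration (Br2, LiBr, pyridine, O2 atmosphere). Both operations are established for enol-ester- and enol-phosphate-terminated cyclisations.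

**Step 4 (homologation).** The most likely failure is enolisation of the γ-bromo ketone by the basic ylide in competition with addition, followed by intramolecular displacement of bromide (cyclopropane formation) or simple return of ketone. The fallback sets out from 5 and returns at 9 and avoids strong base. Takai–Lombardo methylenation (Zn, CH2Br2, TiCl4, THF/CH2Cl2, 0 °C) gives (1S)-1-bromo-2,2-dimethyl-4-methylidenecyclohexane F8. Hydroboration–oxidation (9-borabicyclo[3.3.1]nonane, THF; NaBO3·4H2O) gives [(4S)-4-bromo-3,3-dimethylcyclohexyl]methanol F9 as C1 epimers. Dess–Martin oxidation returns 9, which is equilibrated at C1′ with dilute acid as in step 4.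

## Further compounds

F1 | step 10 | (1R)-1-[(1S,4S)-4-bromo-3,3-dimethylcyclohexyl]-4-methylcyclohex-3-en-1-ol | CC1(C)C[C@@H]([C@@]2(O)CCC(C)=CC2)CC[C@@H]1Br
F2 | step 10 | (1S,2S,4R)-2-bromo-4-[(1S,4S)-4-bromo-3,3-dimethylcyclohexyl]-1-methyl-7-oxabicyclo[2.2.1]heptane | CC1(C)C[C@@H]([C@]23CC[C@](C)(O2)[C@@H](Br)C3)CC[C@@H]1Br
F3 | step 9 | (1S,4S)-4-bromo-N-methoxy-N,3,3-trimethylcyclohexane-1-carboxamide | CC1(C)C[C@@H](C(=O)N(C)OC)CC[C@@H]1Br
F4 | step 9 | (3-methylbut-3-en-1-yl)magnesium bromide | C=C(C)CC[Mg]Br
F5 | step 9 | 1-[(1S,4S)-4-bromo-3,3-dimethylcyclohexyl]-4-methylpent-4-en-1-one | CC1(C)C[C@@H](C(=O)CCC(C)=C)CC[C@@H]1Br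
F6 | step 9 | (4S)-4-[(1S,4S)-4-bromo-3,3-dimethylcyclohexyl]-7-methylocta-1,7-dien-4-ol | CC1(C)C[C@@H]([C@](CC=C)(O)CCC(C)=C)CC[C@@H]1Br
F7 | step 2 | 4-(chloromercurio)-3,3-dimethylcyclohexan-1-one (racemate) | CC1(C)CC(=O)CCC1[Hg]Cl
F8 | step 4 | (1S)-1-bromo-2,2-dimethyl-4-methylidenecyclohexane | CC1(C)CC(=C)CC[C@@H]1Br
F9 | step 4 | [(4S)-4-bromo-3,3-dimethylcyclohexyl]methanol (C1 epimers) | CC1(C)CC(CO)CC[C@@H]1Br
A1 | alternative 1 | 3-bromo-5-[(1S,4S)-4-bromo-3,3-dimethylcyclohexyl]-2-methylfuran | CC1(C)C[C@@H](c2cc(Br)c(C)o2)CC[C@@H]1Br
A2 | alternative 1 | 2,2,2-trifluoroethyl prop-2-enoate | C=CC(=O)OCC(F)(F)F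
A3 | alternative 1 | 2,2,2-trifluoroethyl (1R,2S,4R)-6-bromo-4-[(1S,4S)-4-bromo-3,3-dimethylcyclohexyl]-1-methyl-7-oxabicyclo[2.2.1]hept-5-ene-2-carboxylate | CC1(C)C[C@@H]([C@@]23C[C@H](C(=O)OCC(F)(F)F)[C@@](C)(O2)C(Br)=C3)CC[C@@H]1Br
A4 | alternative 2 | 2-{1-[(1S,4S)-4-bromo-3,3-dimethylcyclohexyl]ethenyl}-4,4,5,5-tetramethyl-1,3,2-dioxaborolane | CC1(C)C[C@@H](C(=C)B2OC(C)(C)C(C)(C)O2)CC[C@@H]1Br
A5 | alternative 2 | (3-methylbut-3-en-1-yl)lithium | [Li]CCC(C)=C
A6 | alternative 2 | bromoethene | C=CBr
A7 | alternative 2 | 2-{(4R)-4-[(1S,4S)-4-bromo-3,3-dimethylcyclohexyl]-7-methylocta-1,7-dien-4-yl}-4,4,5,5-tetramethyl-1,3,2-dioxaborolane | CC1(C)C[C@@H]([C@@](B2OC(C)(C)C(C)(C)O2)(CC=C)CCC(C)=C)CC[C@@H]1Br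
A8 | alternative 3 | (1R,2R,4S)-2-bromo-1-methyl-4-(6-methylhepta-1,5-dien-2-yl)-7-oxabicyclo[2.2.1]heptane | CC(C)=CCCC(=C)[C@@]12CC[C@@](C)(O1)[C@H](Br)C2
A9 | alternative 3 | (1R,2R,4S)-2-bromo-4-[(4S)-4-bromo-5,5-dimethylcyclohex-1-en-1-yl]-1-methyl-7-oxabicyclo[2.2.1]heptane | CC1(C)CC(=CC[C@@H]1Br)[C@@]23CC[C@@](C)(O2)[C@H](Br)C3
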